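**Retrosynthetic overview**
- Target 19 ⇐ silyl ether/methyl ester 17 ⇐ C9–C11 bond by B-alkyl Suzuki–Miyaura coupling of bicyclic enol triflate 9 with the 9-BBN adduct 16 of aryl diene 15 (15 from methyl 4-hydroxybenzoate 10 and prenyl bromide 11).
- 9 ⇐ trans-decalone 7 ⇐ linear dienone 6 ⇐ enedione 3: the C6 oxygen is deleted through its C5=C6 dienol triflate 5, and H5 is put back by hydrogenation anti to C20.
- 3 ⇐ 2,6-dimethyl-1,4-benzoquinone 1 + 4-methylpenta-1,3-diene 2 by a catalytic enantioselective Diels–Alder reaction that closes ring A (bonds C1–C10 and C4–C5) and sets C10.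
- Feature: ring B (C5–C10) with C17 on C8, C20 on C10 and the chain attachment (oxygen handle) at C9 is the substitution pattern of the flat, C2v-symmetric quinone 1. Ring B is bought, ring A is made in the key step, and the arene is attached last.

Key step: step 1

Numbering: labdane numbering is used for the decalin (ring A C1–C5/C10, ring B C5–C10, C17 on C8, C20 on C10, chain C11–C15 from C9, C16 on C13); the target is the (5R,10R) trans-fused compound.
Assumption: the (S)-configured catalyst is assigned to the 10R adduct from the accepted pre-transition-state model (quinone oxygen on boron, α-C–H···O contact, one enone face covered by an aryl group); should the adduct prove antipodal, the (R)-catalyst is used with no other change.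

**Route**

Step 1
Reactants: 1 2,6-dimethyl-1,4-benzoquinone; 2 4-methylpenta-1,3-diene
Product: 3 (4aS,8aR)-2,5,5,8a-tetramethyl-4a,5,8,8a-tetrahydronaphthalene-1,4-dione (cis-fused)
Conditions: (S)-diphenylprolinol-derived B-(o-tolyl)oxazaborolidine/Tf2NH (20 mol %), 2 (5 equiv, slow addition), CH2Cl2, −78 → −40 °C
Reagents that add atoms: none
Why: Diels–Alder reaction under chiral oxazaborolidinium (cationic boron Lewis acid) catalysis, the established enantioselective reaction type for methyl-substituted 1,4-benzoquinones with 1-substituted dienes. The catalyst binds the C4 carbonyl of 1 (flanked by two CH, more basic because both β-methyl groups donate into it, and the less hindered oxygen) at the lone pair syn to C3–H, which makes C2(Me)=C3(H) the activated dienophile with C2 as β-carbon. The [4+2] addition is concerted but asynchronous: the unsubstituted CH2 terminus of 2 (largest HOMO coefficient) bonds to the methyl-bearing β-carbon (C1–C10) ahead of the bond from the CMe2 terminus to the α-CH (C4–C5), so ring A is closed by intermolecular suprafacial [4π+2π] cycloaddition. C10 is controlled by the catalyst, whose aryl group covers one face of the bound enone so that the diene adds to the open face, and C5 is cis to the C10 methyl simply because the addition is suprafacial (this centre is erased in step 2 and reset in step 4). The step needs regioselectivity, which electronic ('ortho' orientation to the coordinated carbonyl, tertiary allyl-cation character at the CMe2 end) and steric factors (the alternative joins two fully substituted carbons) both secure, and enantioface selectivity, which is purely catalyst-controlled because the two ring double bonds of 1 are symmetry-related; the adduct enedione is a poorer dienophile than 1, so double addition is not expected. The weak point is the small s-cis population of 2 caused by its Z-methyl group, which is answered by excess diene, slow addition and the strongest practical activation.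

Step 2
Reactants: 3 (4aS,8aR)-2,5,5,8a-tetramethyl-4a,5,8,8a-tetrahydronaphthalene-1,4-dione
Product: 5 (4aR)-3,4a,8,8-tetramethyl-4-oxo-4,4a,5,8-tetrahydronaphthalen-1-yl trifluoromethanesulfonate, via potassium dienolate 4 (not isolated)
Conditions: KHMDS (1.1 equiv), THF, −78 °C; PhNTf2 (1.2 equiv), −78 → 0 °C
Reagents that add atoms: N-phenylbis(trifluoromethanesulfonimide), O=S(=O)(N(c1ccccc1)S(=O)(=O)C(F)(F)F)C(F)(F)F
Why: Kinetic enolate formation and O-sulfonylation (enol triflate synthesis): the C6 carbonyl of the enedione can enolise only toward C5 because C7 is sp2, and C5–H is the acidic α′-hydrogen of such quinone adducts, so a single cross-conjugated dienolate forms and is trapped on oxygen; the C5 stereocentre is deliberately erased, and quaternary C10 prevents aromatisation.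

Step 3
Reactants: 5 (4aR)-3,4a,8,8-tetramethyl-4-oxo-4,4a,5,8-tetrahydronaphthalen-1-yl trifluoromethanesulfonate
Product: 6 (8aR)-2,5,5,8a-tetramethyl-8,8a-dihydronaphthalen-1(5H)-one
Conditions: Pd(OAc)2 (5 mol %), PPh3 (10 mol %), HCO2H, Et3N, DMF, 60 °C
Reagents that add atoms: none
Why: Palladium-catalysed formate reduction of an enol triflate (oxidative addition, formate–triflate exchange, decarboxylation to Pd–H, reductive elimination) replaces C6–OTf by C6–H without touching the ketone or the ring A alkene; the resulting 6,6-disubstituted cyclohexa-2,4-dienone cannot tautomerise to a phenol and is hindered at both diene termini against dimerisation.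

Step 4
Reactants: 6 (8aR)-2,5,5,8a-tetramethyl-8,8a-dihydronaphthalen-1(5H)-one
Product: 7 (4aR,8aR)-2,5,5,8a-tetramethyloctahydronaphthalen-1(2H)-one (trans-fused; mixture of C2 epimers)
Conditions: H2 (5 bar), 10% Pd/C, EtOAc, rt
Reagents that add atoms: none
Why: Heterogeneous catalytic hydrogenation saturates C2=C3, C7=C8 and C5=C6; with ring A as a chair, C20 and the axial C4 methyl are syn-axial and stand on the same face directly beside C5, so hydrogen should be delivered to C5 from the opposite face and H5 ends trans to C20 (the same facial sense as hydrogenation of 4,4-dimethyl-Δ5-steroids to their trans-fused dihydro derivatives); the C8 methyl centre forms as a mixture, which is of no consequence because C8 becomes sp2 in step 5.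

Step 5
Reactants: 7 (4aR,8aR)-2,5,5,8a-tetramethyloctahydronaphthalen-1(2H)-one
Product: 9 (4aR,8aR)-2,5,5,8a-tetramethyl-3,4,4a,5,6,7,8,8a-octahydronaphthalen-1-yl trifluoromethanesulfonate, via lithium enolate 8 (not isolated)
Conditions: LDA (1.3 equiv), THF, −78 → 0 °C; PhNTf2 (1.3 equiv), 0 °C → rt
Reagents that add atoms: N-phenylbis(trifluoromethanesulfonimide), O=S(=O)(N(c1ccccc1)S(=O)(=O)C(F)(F)F)C(F)(F)F
Why: Enolate O-triflation: C10 is quaternary, so the C9 ketone can be deprotonated only at C8 and both C8 epimers give the same tetrasubstituted enolate, which is converted into the C8=C9 enol triflate as is known for 2,2,6-trimethylcyclohexanone; C5 and C10 are not enolisable and stay untouched.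

Step 6
Reactants: 10 methyl 4-hydroxybenzoate; 11 prenyl bromide (1-bromo-3-methylbut-2-ene)
Product: 12 methyl 4-hydroxy-3-(3-methylbut-2-en-1-yl)benzoate
Conditions: NaH (1.05 equiv), toluene, 0 °C → rt; 11 (1.1 equiv), rt
Reagents that add atoms: none
Why: ortho-C-Alkylation of a sodium phenoxide in a non-polar solvent, where the tight ion pair shields oxygen and the allylic bromide is attacked by the ortho carbon (para is blocked by the ester), followed by re-aromatisation; the O-prenyl ether is the expected by-product and is removed by chromatography.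

Step 7
Reactants: 12 methyl 4-hydroxy-3-(3-methylbut-2-en-1-yl)benzoate
Product: 13 methyl 3-(3-methylbut-2-en-1-yl)-4-[(triisopropylsilyl)oxy]benzoate
Conditions: TIPSCl, imidazole, DMF, rt → 40 °C
Reagents that add atoms: triisopropylsilyl chloride, CC(C)[Si](Cl)(C(C)C)C(C)C
Why: Standard imidazole-assisted silylation of a phenol; the triisopropylsilyl ether shields the phenol from the ylide, the borane and palladium, and is later removed by hydroxide together with the ester, so no acid is needed at the end.

Step 8
Reactants: 13 methyl 3-(3-methylbut-2-en-1-yl)-4-[(triisopropylsilyl)oxy]benzoate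
Product: 14 methyl 3-[(2E)-3-methyl-4-oxobut-2-en-1-yl]-4-[(triisopropylsilyl)oxy]benzoate
Conditions: SeO2 (1.2 equiv), 1,4-dioxane, 80 °C
Reagents that add atoms: selenium dioxide, O=[Se]=O
Why: Selenium dioxide allylic oxidation (ene reaction, [2,3]-sigmatropic shift, further oxidation to the aldehyde) attacks the methyl group trans to the chain on the more substituted alkene carbon and so should give the (E)-enal with the C13=C14 geometry of the target; the benzylic/allylic CH2 on the less substituted alkene carbon is not a site of this reaction.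

Step 9
Reactants: 14 methyl 3-[(2E)-3-methyl-4-oxobut-2-en-1-yl]-4-[(triisopropylsilyl)oxy]benzoate
Product: 15 methyl 3-[(2E)-3-methylpenta-2,4-dien-1-yl]-4-[(triisopropylsilyl)oxy]benzoate
Conditions: Ph3PCH3Br, NaHMDS, THF, 0 °C; then 14, −78 → 0 °C
Reagents that add atoms: methyltriphenylphosphonium bromide, C[P+](c1ccccc1)(c1ccccc1)c1ccccc1.[Br-]
Why: Wittig methylenation of the enal with a non-stabilised ylide, which reacts with the aldehyde far faster than with the aryl ester at low temperature and leaves the trisubstituted (E)-alkene untouched.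

Step 10
Reactants: 15 methyl 3-[(2E)-3-methylpenta-2,4-dien-1-yl]-4-[(triisopropylsilyl)oxy]benzoate; 9 (4aR,8aR)-2,5,5,8a-tetramethyl-3,4,4a,5,6,7,8,8a-octahydronaphthalen-1-yl trifluoromethanesulfonate
Product: 17 methyl 3-[(2E)-3-methyl-5-[(4aR,8aR)-2,5,5,8a-tetramethyl-3,4,4a,5,6,7,8,8a-octahydronaphthalen-1-yl]pent-2-en-1-yl]-4-[(triisopropylsilyl)oxy]benzoate, via alkylborane 16 (not isolated)
Conditions: 15 (1.5 equiv), 9-BBN (1.6 equiv), THF, 0 °C → rt; then 9, Pd(OAc)2 (5 mol %), SPhos (10 mol %), K3PO4 (3 M aq), THF, 60 °C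
Reagents that add atoms: none
Why: Hydroboration with 9-BBN is selective for the terminal vinyl group of the diene (boron on C11, anti-Markovnikov; the trisubstituted alkene and the ester do not react, as in the known conversion of such 1,3-dienes into homoallylic boranes), and B-alkyl Suzuki–Miyaura coupling of the borane with the alkenyl triflate forms C9–C11 with both alkenes in place; a bulky electron-rich biarylphosphine is chosen because the triflate is tetrasubstituted and flanked by quaternary C10, and partial loss of the silyl group under the basic conditions would be harmless.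

Step 11
Reactants: 17 methyl 3-[(2E)-3-methyl-5-[(4aR,8aR)-2,5,5,8a-tetramethyl-3,4,4a,5,6,7,8,8a-octahydronaphthalen-1-yl]pent-2-en-1-yl]-4-[(triisopropylsilyl)oxy]benzoate
Product: 19 4-hydroxy-3-[(2E)-3-methyl-5-[(4aR,8aR)-2,5,5,8a-tetramethyl-3,4,4a,5,6,7,8,8a-octahydronaphthalen-1-yl]pent-2-en-1-yl]benzoic acid, via phenol methyl ester 18 (not isolated)
Conditions: LiOH·H2O (8 equiv), THF/MeOH/H2O, 50 °C; then 1 M HCl, 0 °C, to pH 4–5
Reagents that add atoms: lithium hydroxide, [Li+].[OH-]
Why: Hydroxide cleaves the aryl silyl ether of this acidic phenol at silicon and then saponifies the methyl ester; acidification only to pH 4–5 in the cold frees the acid without acid-catalysed chroman formation from the ortho-allylic phenol or migration of the C8=C9 alkene.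

**Compound list**
1 | 2,6-dimethyl-1,4-benzoquinone | CC1=CC(=O)C=C(C)C1=O | starting material
2 | 4-methylpenta-1,3-diene | C=CC=C(C)C | starting material
3 | (4aS,8aR)-2,5,5,8a-tetramethyl-4a,5,8,8a-tetrahydronaphthalene-1,4-dione (cis-fused) | O=C1C(C)=CC(=O)[C@H]2C(C)(C)C=CC[C@@]12C | intermediate
4 | potassium (4aR)-3,4a,8,8-tetramethyl-4-oxo-4,4a,5,8-tetrahydronaphthalen-1-olate (dienolate of 3) | O=C1C(C)=CC([O-])=C2C(C)(C)C=CC[C@@]12C.[K+] | intermediate
5 | (4aR)-3,4a,8,8-tetramethyl-4-oxo-4,4a,5,8-tetrahydronaphthalen-1-yl trifluoromethanesulfonate | O=C1C(C)=CC(OS(=O)(=O)C(F)(F)F)=C2C(C)(C)C=CC[C@@]12C | intermediate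
6 | (8aR)-2,5,5,8a-tetramethyl-8,8a-dihydronaphthalen-1(5H)-one | O=C1C(C)=CC=C2C(C)(C)C=CC[C@@]12C | intermediate
7 | (4aR,8aR)-2,5,5,8a-tetramethyloctahydronaphthalen-1(2H)-one (trans-fused; C2 epimers, C2 left undefined) | CC1C(=O)[C@]2(C)CCCC(C)(C)[C@H]2CC1 | intermediate
8 | lithium (4aR,8aR)-2,5,5,8a-tetramethyl-3,4,4a,5,6,7,8,8a-octahydronaphthalen-1-olate | CC1=C([O-])[C@]2(C)CCCC(C)(C)[C@H]2CC1.[Li+] | intermediate
9 | (4aR,8aR)-2,5,5,8a-tetramethyl-3,4,4a,5,6,7,8,8a-octahydronaphthalen-1-yl trifluoromethanesulfonate | CC1=C(OS(=O)(=O)C(F)(F)F)[C@]2(C)CCCC(C)(C)[C@H]2CC1 | intermediate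
10 | methyl 4-hydroxybenzoate | COC(=O)c1ccc(O)cc1 | starting material
11 | prenyl bromide (1-bromo-3-methylbut-2-ene) | CC(C)=CCBr | starting material
12 | methyl 4-hydroxy-3-(3-methylbut-2-en-1-yl)benzoate | COC(=O)c1ccc(O)c(CC=C(C)C)c1 | intermediate
13 | methyl 3-(3-methylbut-2-en-1-yl)-4-[(triisopropylsilyl)oxy]benzoate | COC(=O)c1ccc(O[Si](C(C)C)(C(C)C)C(C)C)c(CC=C(C)C)c1 | intermediate
14 | methyl 3-[(2E)-3-methyl-4-oxobut-2-en-1-yl]-4-[(triisopropylsilyl)oxy]benzoate | COC(=O)c1ccc(O[Si](C(C)C)(C(C)C)C(C)C)c(C/C=C(\C)C=O)c1 | intermediate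
15 | methyl 3-[(2E)-3-methylpenta-2,4-dien-1-yl]-4-[(triisopropylsilyl)oxy]benzoate | COC(=O)c1ccc(O[Si](C(C)C)(C(C)C)C(C)C)c(C/C=C(\C)C=C)c1 | intermediate
16 | methyl 3-[(2E)-5-(9-borabicyclo[3.3.1]nonan-9-yl)-3-methylpent-2-en-1-yl]-4-[(triisopropylsilyl)oxy]benzoate | COC(=O)c1ccc(O[Si](C(C)C)(C(C)C)C(C)C)c(C/C=C(\C)CCB2C3CCCC2CCC3)c1 | intermediate
17 | methyl 3-[(2E)-3-methyl-5-[(4aR,8aR)-2,5,5,8a-tetramethyl-3,4,4a,5,6,7,8,8a-octahydronaphthalen-1-yl]pent-2-en-1-yl]-4-[(triisopropylsilyl)oxy]benzoate | CC1=C(CC/C(C)=C/Cc2cc(C(=O)OC)ccc2O[Si](C(C)C)(C(C)C)C(C)C)[C@]2(C)CCCC(C)(C)[C@H]2CC1 | intermediate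
18 | methyl 4-hydroxy-3-[(2E)-3-methyl-5-[(4aR,8aR)-2,5,5,8a-tetramethyl-3,4,4a,5,6,7,8,8a-octahydronaphthalen-1-yl]pent-2-en-1-yl]benzoate | CC1=C(CC/C(C)=C/Cc2cc(C(=O)OC)ccc2O)[C@]2(C)CCCC(C)(C)[C@H]2CC1 | intermediate
19 | 4-hydroxy-3-[(2E)-3-methyl-5-[(4aR,8aR)-2,5,5,8a-tetramethyl-3,4,4a,5,6,7,8,8a-octahydronaphthalen-1-yl]pent-2-en-1-yl]benzoic acid | CC1=C(CC/C(C)=C/Cc2cc(C(=O)O)ccc2O)[C@]2(C)CCCC(C)(C)[C@H]2CC1 | target

**Count**
Total steps: 11. Longest linear sequence: 7 (steps 1–5, 10, 11).

**Steps most likely to fail**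

1. Step 1 (cycloaddition). The diene reaches the reactive s-cis conformation only rarely because of its Z-methyl group. Cycloaddition may therefore be slower than acid-initiated oligomerisation of the diene, or a stepwise, less face-selective pathway may take over.
Fallback, setting out from 1 and coming back at 6: mesityl oxide (4-methylpent-3-en-2-one, CC(C)=CC(C)=O) is converted by kinetic deprotonation (LDA, THF, −78 °C; TBSCl, DMPU) into the cross-conjugated diene tert-butyl(dimethyl)[(4-methylpenta-1,3-dien-2-yl)oxy]silane F1. Its 2-oxygen raises the HOMO and evens out the s-cis/s-trans penalty, and 2-silyloxy dienes are the standard partners of this catalyst class. Cycloaddition with 1 under the conditions of step 1 has the same regiochemistry (the 2-oxygen and the CMe2 terminus both make the CH2 end nucleophilic) and should give (4aS,8aR)-7-[(tert-butyldimethylsilyl)oxy]-2,5,5,8a-tetramethyl-4a,5,8,8a-tetrahydronaphthalene-1,4-dione F2. KHMDS/PhNTf2 as in step 2 gives (4aR)-6-[(tert-butyldimethylsilyl)oxy]-3,4a,8,8-tetramethyl-4-oxo-4,4a,5,8-tetrahydronaphthalen-1-yl trifluoromethanesulfonate F3. CsF/PhNTf2 in DME exchanges the silyl enol ether for a second enol triflate, giving (4aR)-3,4a,8,8-tetramethyl-4-oxo-4,4a,5,8-tetrahydronaphthalene-1,6-diyl bis(trifluoromethanesulfonate) F4. Twofold palladium/formate reduction as in step 3 then gives 6.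

2. Step 4 (hydrogenation). The C5=C6 bond lies between two quaternary carbons, so saturation may stall, or hydrogen may be delivered in part to the face bearing C20, giving cis-fused material.
Fallback, setting out from 3 and coming back at 7, which replaces kinetic face control by thermodynamic control: hydrogenation of 3 (H2, Pd/C, EtOAc) gives cis-fused (4aS,8aR)-2,5,5,8a-tetramethyloctahydronaphthalene-1,4-dione F5. Equilibration through the C6 enolate (NaOMe, MeOH) gives trans-fused (4aR,8aR)-2,5,5,8a-tetramethyloctahydronaphthalene-1,4-dione F6, with separation and recycling of remaining cis isomer. Ethane-1,2-dithiol/BF3·OEt2 reacts at the less hindered C6 carbonyl (C9 lies between quaternary C10 and C8–Me) to give the C4 1,3-dithiolane of (4aR,8aR)-2,5,5,8a-tetramethyloctahydronaphthalene-1,4-dione F7. Desulfurisation with deactivated Raney nickel in ethanol gives 7.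

3. Step 10 (B-alkyl coupling). Transmetalation and reductive elimination at the tetrasubstituted alkenyl–palladium centre next to quaternary C10 may be slow, so that hydrolysis of the triflate back to 7 and protodeboronation of the alkylborane take over in the basic aqueous medium.
Fallback, setting out from 15 and 9 and coming back at 17, which moves the coupling to base-free organozinc chemistry: borane 16, made from 15 as in step 10, is oxidised (NaOH, H2O2) to methyl 3-[(2E)-5-hydroxy-3-methylpent-2-en-1-yl]-4-[(triisopropylsilyl)oxy]benzoate F8. An Appel-type reaction (I2, PPh3, imidazole) gives methyl 3-[(2E)-5-iodo-3-methylpent-2-en-1-yl]-4-[(triisopropylsilyl)oxy]benzoate F9. Zinc insertion (Zn dust, LiCl, THF) gives the ester-tolerant alkylzinc iodide iodo{(3E)-5-[5-(methoxycarbonyl)-2-[(triisopropylsilyl)oxy]phenyl]-3-methylpent-3-en-1-yl}zinc F10. Negishi coupling with 9 (Pd(OAc)2, SPhos, THF/NMP, 50 °C) then gives 17.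

**Further compounds**
F1 | step 1 | tert-butyl(dimethyl)[(4-methylpenta-1,3-dien-2-yl)oxy]silane | C=C(O[Si](C)(C)C(C)(C)C)C=C(C)C
F2 | step 1 | (4aS,8aR)-7-[(tert-butyldimethylsilyl)oxy]-2,5,5,8a-tetramethyl-4a,5,8,8a-tetrahydronaphthalene-1,4-dione | O=C1C(C)=CC(=O)[C@H]2C(C)(C)C=C(O[Si](C)(C)C(C)(C)C)C[C@@]12C
F3 | step 1 | (4aR)-6-[(tert-butyldimethylsilyl)oxy]-3,4a,8,8-tetramethyl-4-oxo-4,4a,5,8-tetrahydronaphthalen-1-yl trifluoromethanesulfonate | O=C1C(C)=CC(OS(=O)(=O)C(F)(F)F)=C2C(C)(C)C=C(O[Si](C)(C)C(C)(C)C)C[C@@]12C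
F4 | step 1 | (4aR)-3,4a,8,8-tetramethyl-4-oxo-4,4a,5,8-tetrahydronaphthalene-1,6-diyl bis(trifluoromethanesulfonate) | O=C1C(C)=CC(OS(=O)(=O)C(F)(F)F)=C2C(C)(C)C=C(OS(=O)(=O)C(F)(F)F)C[C@@]12C
F5 | step 4 | (4aS,8aR)-2,5,5,8a-tetramethyloctahydronaphthalene-1,4-dione (cis-fused; C2 epimers) | O=C1C(C)CC(=O)[C@H]2C(C)(C)CCC[C@@]12C
F6 | step 4 | (4aR,8aR)-2,5,5,8a-tetramethyloctahydronaphthalene-1,4-dione (trans-fused; C2 epimers) | O=C1C(C)CC(=O)[C@@H]2C(C)(C)CCC[C@@]12C
F7 | step 4 | C4 1,3-dithiolane (ethane-1,2-diyl dithioketal) of (4aR,8aR)-2,5,5,8a-tetramethyloctahydronaphthalene-1,4-dione | O=C1C(C)CC2(SCCS2)[C@@H]3C(C)(C)CCC[C@@]13C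
F8 | step 10 | methyl 3-[(2E)-5-hydroxy-3-methylpent-2-en-1-yl]-4-[(triisopropylsilyl)oxy]benzoate | COC(=O)c1ccc(O[Si](C(C)C)(C(C)C)C(C)C)c(C/C=C(\C)CCO)c1
F9 | step 10 | methyl 3-[(2E)-5-iodo-3-methylpent-2-en-1-yl]-4-[(triisopropylsilyl)oxy]benzoate | COC(=O)c1ccc(O[Si](C(C)C)(C(C)C)C(C)C)c(C/C=C(\C)CCI)c1
F10 | step 10 | iodo{(3E)-5-[5-(methoxycarbonyl)-2-[(triisopropylsilyl)oxy]phenyl]-3-methylpent-3-en-1-yl}zinc | COC(=O)c1ccc(O[Si](C(C)C)(C(C)C)C(C)C)c(C/C=C(\C)CC[Zn]I)c1
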